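The plan cuts ring A (C1 carbonyl, C2=C3, C4, C5 carbinol, C6; side chain C1', C2') at C1, so that both ring bonds to this carbon, C1–C6 and C1–C2, come from one acyl dianion equivalent, a 2-silyl-1,3-dithiane. The key step exploits the 1,3-relationship between C1 and the oxygen-bearing quaternary C5: in one flask the dithiane anion opens a C5–C6 epoxide at C6, silicon passes from C1 to the C5 oxygen, and the renewed C1 carbanion closes the six-membered ring on a chloride at C2. The precursor is an enantiopure 2,2-disubstituted oxirane carrying a 3-chloropropyl arm (C4–C2) and the dithiane-masked linoleoyl chain.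

Key step: step 12

Remark: the R/S descriptor of C5 changes along the route only because the CIP priorities of its neighbours change; its spatial arrangement is fixed in step 4 and no later step makes or breaks a bond at this carbon.

Assumption: the sense of the titanium–tartrate epoxidation is taken from the usual facial rule for 2-substituted allylic alcohols, and the enantiomeric purity of the epoxy alcohol should be checked before it is carried on.

Step 1
Reactants: 1 triethyl phosphonoacetate; 2 1-bromo-3-chloropropane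
Product: 4 ethyl 5-chloro-2-(diethoxyphosphoryl)pentanoate (racemic), via sodium enolate 3 (not isolated)
Conditions: NaH, THF/DMF, 0 → 50 °C
Reagents that add atoms: none
Why: SN2 C-alkylation of the phosphonoacetate enolate should take place at the bromide end only, since chloride is much the poorer leaving group.

Step 2
Reactants: 4 ethyl 5-chloro-2-(diethoxyphosphoryl)pentanoate
Product: 5 ethyl 5-chloro-2-methylidenepentanoate
Conditions: 37 % aq. HCHO, K2CO3, H2O, rt → 60 °C
Reagents that add atoms: formaldehyde, C=O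
Why: Horner–Wadsworth–Emmons olefination with formaldehyde in aqueous carbonate should give the 1,1-disubstituted acrylate directly, the mild base leaving the alkyl chloride alone.

Step 3
Reactants: 5 ethyl 5-chloro-2-methylidenepentanoate
Product: 6 2-(3-chloropropyl)prop-2-en-1-ol
Conditions: DIBAL-H (2.2 equiv), CH2Cl2, –78 → 0 °C; aq. Rochelle salt
Reagents that add atoms: none
Why: DIBAL-H 1,2-reduction of an α-substituted acrylate should stop cleanly at the allylic alcohol at low temperature without touching the chloride.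

Step 4
Reactants: 6 2-(3-chloropropyl)prop-2-en-1-ol
Product: 7 (R)-[2-(3-chloropropyl)oxiran-2-yl]methanol
Conditions: Ti(OiPr)4 (10 mol %), D-(−)-diisopropyl tartrate (12 mol %), t-BuOOH, 4 Å MS, CH2Cl2, –20 °C
Reagents that add atoms: tert-butyl hydroperoxide, CC(C)(C)OO
Why: Sharpless asymmetric epoxidation with the D-(−)-tartrate should deliver oxygen to the alkene face that gives the (R)-epoxy alcohol, which sets the only stereocentre of the target (C5), while catalytic loading and molecular sieves limit opening of the sensitive 2,2-disubstituted epoxide.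

Step 5
Reactants: 7 (R)-[2-(3-chloropropyl)oxiran-2-yl]methanol
Product: 8 (S)-2-(3-chloropropyl)-2-[(triphenylmethoxy)methyl]oxirane
Conditions: TrCl, Et3N, DMAP (cat.), CH2Cl2, rt
Reagents that add atoms: trityl chloride, ClC(c1ccccc1)(c1ccccc1)c1ccccc1
Why: DMAP-catalysed tritylation of the primary alcohol should give a base-stable, acid-labile ether that cannot migrate to a neighbouring alkoxide and that marks the carbon which later becomes C6.

Step 6
Reactants: 9 linoleyl alcohol
Product: 10 (9Z,12Z)-octadeca-9,12-dienal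
Conditions: Dess–Martin periodinane, NaHCO3, CH2Cl2, 0 °C → rt
Reagents that add atoms: none
Why: Dess–Martin oxidation should convert the primary alcohol into the aldehyde under buffered, non-radical conditions that leave the skipped (Z,Z)-diene untouched.

Step 7
Reactants: 10 (9Z,12Z)-octadeca-9,12-dienal; 11 propane-1,3-dithiol
Product: 12 2-[(8Z,11Z)-heptadeca-8,11-dien-1-yl]-1,3-dithiane
Conditions: BF3·OEt2 (0.2 equiv), CH2Cl2, –20 → 0 °C
Reagents that add atoms: none
Why: Lewis acid-catalysed dithioacetalisation of the aldehyde should proceed at low temperature, where the diene is not isomerised.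

Step 8
Reactants: 12 2-[(8Z,11Z)-heptadeca-8,11-dien-1-yl]-1,3-dithiane; 8 (S)-2-(3-chloropropyl)-2-[(triphenylmethoxy)methyl]oxirane
Product: 14 (2S)-5-chloro-2-({2-[(8Z,11Z)-heptadeca-8,11-dien-1-yl]-1,3-dithian-2-yl}methyl)-1-(triphenylmethoxy)pentan-2-ol, via lithiated dithiane 13 (not isolated)
Conditions: t-BuLi, THF/HMPA (10:1), –78 °C, 10 min; then 8, –78 → –25 °C; aq. NH4Cl
Reagents that add atoms: none
Why: Corey–Seebach umpolung, in which the lithiated dithiane should open the epoxide at its unsubstituted CH2 carbon by SN2 attack and form the C1'–C2' bond without touching the stereocentre, the brief cold lithiation sparing the doubly allylic CH2 and the chloride being too poor a leaving group to compete.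

Step 9
Reactants: 14 (2S)-5-chloro-2-({2-[(8Z,11Z)-heptadeca-8,11-dien-1-yl]-1,3-dithian-2-yl}methyl)-1-(triphenylmethoxy)pentan-2-ol
Product: 15 (2S)-5-chloro-2-({2-[(8Z,11Z)-heptadeca-8,11-dien-1-yl]-1,3-dithian-2-yl}methyl)pentane-1,2-diol
Conditions: TsOH·H2O (10 mol %), MeOH/CH2Cl2, rt
Reagents that add atoms: none
Why: Acid-catalysed SN1 solvolysis of the trityl ether, with the trityl cation trapped by methanol, should free the primary hydroxyl while dithiane, tertiary alcohol, chloride and diene are inert to dilute acid.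

Step 10
Reactants: 15 (2S)-5-chloro-2-({2-[(8Z,11Z)-heptadeca-8,11-dien-1-yl]-1,3-dithian-2-yl}methyl)pentane-1,2-diol
Product: 17 (S)-2-(3-chloropropyl)-2-({2-[(8Z,11Z)-heptadeca-8,11-dien-1-yl]-1,3-dithian-2-yl}methyl)oxirane, via primary mesylate 16 (not isolated)
Conditions: MsCl, Et3N, CH2Cl2, –20 °C; then K2CO3, MeOH, 0 °C → rt
Reagents that add atoms: none
Why: Selective mesylation of the primary hydroxyl and intramolecular Williamson closure (3-exo-tet) by the tertiary alkoxide should give the oxirane with C5 untouched, the far better sulfonate leaving group outpacing any attack on the chloride.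

Step 11
Reactants: 18 1,3-dithiane
Product: 20 2-(tert-butyldimethylsilyl)-1,3-dithiane, via 2-lithio-1,3-dithiane 19 (not isolated)
Conditions: n-BuLi, THF, –30 °C; then TBSCl, –78 °C → rt
Reagents that add atoms: tert-butyldimethylsilyl chloride, CC(C)(C)[Si](C)(C)Cl
Why: Deprotonation of the dithiane and C-silylation of the lithio species with the silyl chloride is the standard route to 2-silyl dithianes.

Step 12
Reactants: 20 2-(tert-butyldimethylsilyl)-1,3-dithiane; 17 (S)-2-(3-chloropropyl)-2-({2-[(8Z,11Z)-heptadeca-8,11-dien-1-yl]-1,3-dithian-2-yl}methyl)oxirane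
Product: 24 (8R)-8-[(tert-butyldimethylsilyl)oxy]-8-({2-[(8Z,11Z)-heptadeca-8,11-dien-1-yl]-1,3-dithian-2-yl}methyl)-1,5-dithiaspiro[5.5]undecane, via lithiated silyl dithiane 21 (not isolated), via lithium alkoxide 22 (not isolated), via relay carbanion 23 (not isolated)
Conditions: t-BuLi, Et2O, –78 → –45 °C; then 17, Et2O, –78 → –25 °C; then HMPA/THF, –78 → 0 °C
Reagents that add atoms: none
Why: The lithiated silyl dithiane 21 opens the oxirane of 17 at its CH2 carbon (C6) by SN2 attack assisted by lithium coordination in ether, giving the tertiary lithium alkoxide 22 and the C1–C6 bond while C5 is not touched. HMPA then triggers the 1,4-shift of silicon from C1 to the C5 oxygen (Brook rearrangement), which protects that oxygen and regenerates a sulfur-stabilised carbanion at C1 (23). This carbanion displaces the primary chloride at C2 in a 6-exo-tet closure, so ring A is formed with both of its new bonds made at C1. The closest known reaction type is the silyl dithiane anion-relay coupling of epoxides in its intramolecular form, the carbocyclisation of epoxy halides and epoxy sulfonates. No stereocentre is formed; C5 is carried over from the Sharpless-derived epoxide because no bond to it is made or broken. The step needs the epoxide to react before the chloride and the alkylation to follow the silyl shift, which should be secured by the poor leaving group (chloride is inert to the hindered, ether-aggregated anion at low temperature, while the strained epoxide is lithium-activated), by the late addition of HMPA and by the intramolecular nature of the final alkylation.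

Step 13
Reactants: 24 (8R)-8-[(tert-butyldimethylsilyl)oxy]-8-({2-[(8Z,11Z)-heptadeca-8,11-dien-1-yl]-1,3-dithian-2-yl}methyl)-1,5-dithiaspiro[5.5]undecane
Product: 25 (3R)-3-[(tert-butyldimethylsilyl)oxy]-3-[(10Z,13Z)-2-oxononadeca-10,13-dien-1-yl]cyclohexan-1-one
Conditions: MeI, CaCO3, MeCN/H2O (9:1), 45 °C
Reagents that add atoms: water, O
Why: Alkylative hydrolysis of both dithioacetals (S-methylation, then hydrolysis of the sulfonium salts) should unmask the two ketones under buffered, non-oxidising conditions that spare the diene and the tertiary silyl ether.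

Step 14
Reactants: 25 (3R)-3-[(tert-butyldimethylsilyl)oxy]-3-[(10Z,13Z)-2-oxononadeca-10,13-dien-1-yl]cyclohexan-1-one
Product: 26 (5S)-5-[(tert-butyldimethylsilyl)oxy]-5-[(10Z,13Z)-2-oxononadeca-10,13-dien-1-yl]-2-(phenylselanyl)cyclohexan-1-one (both C2 epimers)
Conditions: N-(phenylselanyl)phthalimide, (S)-N-(pyrrolidin-2-ylmethyl)trifluoromethanesulfonamide (10 mol %), CH2Cl2, rt
Reagents that add atoms: N-(phenylselanyl)phthalimide, O=C1N([Se]c2ccccc2)C(=O)c2ccccc12
Why: Enamine-catalysed α-selenenylation, in which the cyclohexanone should condense with the secondary amine far more readily than the acyclic ketone flanked by two methylene groups and the enamine should form toward C2 because C6 is neopentylic, so that selenium enters at C2 of ring A (its configuration there is irrelevant).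

Step 15
Reactants: 26 (5S)-5-[(tert-butyldimethylsilyl)oxy]-5-[(10Z,13Z)-2-oxononadeca-10,13-dien-1-yl]-2-(phenylselanyl)cyclohexan-1-one
Product: 28 (5S)-5-[(tert-butyldimethylsilyl)oxy]-5-[(10Z,13Z)-2-oxononadeca-10,13-dien-1-yl]cyclohex-2-en-1-one, via selenoxide 27 (not isolated)
Conditions: 30 % H2O2, pyridine, CH2Cl2, 0 °C → rt
Reagents that add atoms: none
Why: Selenoxide syn-elimination can only remove a hydrogen from C3 and should therefore give the C2–C3 enone at 0 °C without acid, oxygen gas or a transition metal, all of which would endanger the skipped diene or the β-silyloxy ketone.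

Step 16
Reactants: 28 (5S)-5-[(tert-butyldimethylsilyl)oxy]-5-[(10Z,13Z)-2-oxononadeca-10,13-dien-1-yl]cyclohex-2-en-1-one
Product: 29 (5S)-5-hydroxy-5-[(10Z,13Z)-2-oxononadeca-10,13-dien-1-yl]cyclohex-2-en-1-one
Conditions: HF·pyridine, pyridine, THF, 0 °C → rt
Reagents that add atoms: none
Why: Fluoride-mediated cleavage of the tertiary silyl ether in a pyridine-buffered medium should release the tertiary alcohol without altering C5, the buffer being chosen to suppress β-elimination toward the phenol.

Compound list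
1 | triethyl phosphonoacetate | CCOC(=O)CP(=O)(OCC)OCC | starting material
2 | 1-bromo-3-chloropropane | ClCCCBr | starting material
3 | sodium enolate of triethyl phosphonoacetate (not isolated) | CCOC(=O)[CH-]P(=O)(OCC)OCC.[Na+] | intermediate
4 | ethyl 5-chloro-2-(diethoxyphosphoryl)pentanoate (racemic) | CCOC(=O)C(CCCCl)P(=O)(OCC)OCC | intermediate
5 | ethyl 5-chloro-2-methylidenepentanoate | CCOC(=O)C(=C)CCCCl | intermediate
6 | 2-(3-chloropropyl)prop-2-en-1-ol | OCC(=C)CCCCl | intermediate
7 | (R)-[2-(3-chloropropyl)oxiran-2-yl]methanol | ClCCC[C@@]1(CO)CO1 | intermediate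
8 | (S)-2-(3-chloropropyl)-2-[(triphenylmethoxy)methyl]oxirane | ClCCC[C@@]1(COC(c2ccccc2)(c2ccccc2)c2ccccc2)CO1 | intermediate
9 | linoleyl alcohol, (9Z,12Z)-octadeca-9,12-dien-1-ol | CCCCC/C=C\C/C=C\CCCCCCCCO | starting material
10 | (9Z,12Z)-octadeca-9,12-dienal | CCCCC/C=C\C/C=C\CCCCCCCC=O | intermediate
11 | propane-1,3-dithiol | SCCCS | starting material
12 | 2-[(8Z,11Z)-heptadeca-8,11-dien-1-yl]-1,3-dithiane | CCCCC/C=C\C/C=C\CCCCCCCC1SCCCS1 | intermediate
13 | 2-lithio-2-[(8Z,11Z)-heptadeca-8,11-dien-1-yl]-1,3-dithiane (not isolated) | [Li]C1(CCCCCCC/C=C\C/C=C\CCCCC)SCCCS1 | intermediate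
14 | (2S)-5-chloro-2-({2-[(8Z,11Z)-heptadeca-8,11-dien-1-yl]-1,3-dithian-2-yl}methyl)-1-(triphenylmethoxy)pentan-2-ol | ClCCC[C@@](O)(COC(c1ccccc1)(c1ccccc1)c1ccccc1)CC1(CCCCCCC/C=C\C/C=C\CCCCC)SCCCS1 | intermediate
15 | (2S)-5-chloro-2-({2-[(8Z,11Z)-heptadeca-8,11-dien-1-yl]-1,3-dithian-2-yl}methyl)pentane-1,2-diol | ClCCC[C@@](O)(CO)CC1(CCCCCCC/C=C\C/C=C\CCCCC)SCCCS1 | intermediate
16 | primary methanesulfonate of diol 15 (not isolated) | ClCCC[C@@](O)(COS(C)(=O)=O)CC1(CCCCCCC/C=C\C/C=C\CCCCC)SCCCS1 | intermediate
17 | (S)-2-(3-chloropropyl)-2-({2-[(8Z,11Z)-heptadeca-8,11-dien-1-yl]-1,3-dithian-2-yl}methyl)oxirane | ClCCC[C@]1(CC2(CCCCCCC/C=C\C/C=C\CCCCC)SCCCS2)CO1 | intermediate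
18 | 1,3-dithiane | C1CSCSC1 | starting material
19 | 2-lithio-1,3-dithiane (not isolated) | [Li]C1SCCCS1 | intermediate
20 | 2-(tert-butyldimethylsilyl)-1,3-dithiane | CC(C)(C)[Si](C)(C)C1SCCCS1 | intermediate
21 | 2-lithio-2-(tert-butyldimethylsilyl)-1,3-dithiane (not isolated) | CC(C)(C)[Si](C)(C)C1([Li])SCCCS1 | intermediate
22 | lithium alkoxide from epoxide opening at C6, C5 configured as in 17 (not isolated) | ClCCC[C@](O[Li])(CC1(CCCCCCC/C=C\C/C=C\CCCCC)SCCCS1)CC1([Si](C)(C)C(C)(C)C)SCCCS1 | intermediate
23 | C1-lithiated dithiane after silyl shift to the C5 oxygen, C5 configured as in 17 (not isolated) | ClCCC[C@](O[Si](C)(C)C(C)(C)C)(CC1(CCCCCCC/C=C\C/C=C\CCCCC)SCCCS1)CC1([Li])SCCCS1 | intermediate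
24 | (8R)-8-[(tert-butyldimethylsilyl)oxy]-8-({2-[(8Z,11Z)-heptadeca-8,11-dien-1-yl]-1,3-dithian-2-yl}methyl)-1,5-dithiaspiro[5.5]undecane | CCCCC/C=C\C/C=C\CCCCCCCC1(SCCCS1)C[C@@]2(O[Si](C)(C)C(C)(C)C)CCCC3(SCCCS3)C2 | intermediate
25 | (3R)-3-[(tert-butyldimethylsilyl)oxy]-3-[(10Z,13Z)-2-oxononadeca-10,13-dien-1-yl]cyclohexan-1-one | CCCCC/C=C\C/C=C\CCCCCCCC(=O)C[C@@]1(O[Si](C)(C)C(C)(C)C)CCCC(=O)C1 | intermediate
26 | (5S)-5-[(tert-butyldimethylsilyl)oxy]-5-[(10Z,13Z)-2-oxononadeca-10,13-dien-1-yl]-2-(phenylselanyl)cyclohexan-1-one (both C2 epimers) | CCCCC/C=C\C/C=C\CCCCCCCC(=O)C[C@@]1(O[Si](C)(C)C(C)(C)C)CCC([Se]c2ccccc2)C(=O)C1 | intermediate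
27 | selenoxide of 26 (not isolated) | CCCCC/C=C\C/C=C\CCCCCCCC(=O)C[C@@]1(O[Si](C)(C)C(C)(C)C)CCC([Se](=O)c2ccccc2)C(=O)C1 | intermediate
28 | (5S)-5-[(tert-butyldimethylsilyl)oxy]-5-[(10Z,13Z)-2-oxononadeca-10,13-dien-1-yl]cyclohex-2-en-1-one | CCCCC/C=C\C/C=C\CCCCCCCC(=O)C[C@@]1(O[Si](C)(C)C(C)(C)C)CC=CC(=O)C1 | intermediate
29 | (5S)-5-hydroxy-5-[(10Z,13Z)-2-oxononadeca-10,13-dien-1-yl]cyclohex-2-en-1-one (CNP0252404.1) | CCCCC/C=C\C/C=C\CCCCCCCC(=O)C[C@@]1(O)CC=CC(=O)C1 | target

Total step count: 16. Longest linear sequence: 13 steps (steps 1–5, 8–10, 12–16).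

Steps most likely to fail

Step 12 (key step). The silyl shift onto the crowded tertiary alkoxide may be slow, so that the alkoxide attacks the chloropropyl arm instead (tetrahydrofuran closure). The dithiane anion may also alkylate at the chloride before it opens the hindered epoxide. The fallback separates the events and sets out from 17. Opening of the epoxide at C6 with 2-lithio-1,3-dithiane 19 (THF, –30 → 0 °C) should give 5-chloro-1-(1,3-dithian-2-yl)-2-({2-[(8Z,11Z)-heptadeca-8,11-dien-1-yl]-1,3-dithian-2-yl}methyl)pentan-2-ol F1. Silylation of the tertiary hydroxyl (TBSOTf, 2,6-lutidine, CH2Cl2) should give its tert-butyldimethylsilyl ether F2. Deprotonation of the monosubstituted dithiane (n-BuLi, THF/HMPA, –78 °C → rt) then closes ring A by the classical intramolecular dithiane alkylation of the chloride and returns to 24.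

Step 14. Chemoselectivity may be lost through enamine formation and selenenylation on the acyclic ketone toward C3', or the amine may promote β-elimination of the silyloxy group. The fallback takes the chain ketone out of play and sets out from 25. The cyclohexanone carbonyl is ketalised selectively (1,2-bis(trimethylsilyloxy)ethane, TMSOTf cat., CH2Cl2, –78 °C; cyclohexanones ketalise far faster than hindered acyclic ketones) to 7-[(tert-butyldimethylsilyl)oxy]-7-[(10Z,13Z)-2-oxononadeca-10,13-dien-1-yl]-1,4-dioxaspiro[4.5]decane F3. NaBH4 in MeOH reduces the chain ketone to 7-[(tert-butyldimethylsilyl)oxy]-7-[(10Z,13Z)-2-hydroxynonadeca-10,13-dien-1-yl]-1,4-dioxaspiro[4.5]decane F4. PPTS in wet acetone frees the ring ketone to give 3-[(tert-butyldimethylsilyl)oxy]-3-[(10Z,13Z)-2-hydroxynonadeca-10,13-dien-1-yl]cyclohexan-1-one F5. Its dianion (LDA, 2.2 equiv, THF, –78 °C; alkoxide plus kinetic C2 enolate) is treated with N-tert-butylbenzenesulfinimidoyl chloride, which dehydrogenates the enolate to the C2–C3 enone and oxidises the alkoxide back to the ketone, returning to 28.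

Step 16. Cleavage of the hindered tertiary silyl ether may be slow, and during it acid- or fluoride-promoted loss of the C5 oxygen from the enone would end in aromatisation of ring A. The fallback unmasks the alcohol before the enone exists and sets out from 26. HF·pyridine (pyridine, THF) removes the silyl group at the saturated stage to give (5S)-5-hydroxy-5-[(10Z,13Z)-2-oxononadeca-10,13-dien-1-yl]-2-(phenylselanyl)cyclohexan-1-one F6. Oxidation to the selenoxide and syn-elimination (H2O2, pyridine, CH2Cl2, 0 °C) then becomes the last, near-neutral operation and gives 29 directly.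

Further compounds
F1 | step 12 | 5-chloro-1-(1,3-dithian-2-yl)-2-({2-[(8Z,11Z)-heptadeca-8,11-dien-1-yl]-1,3-dithian-2-yl}methyl)pentan-2-ol, carbinol carbon configured as C5 of 17 | ClCCC[C@](O)(CC1(CCCCCCC/C=C\C/C=C\CCCCC)SCCCS1)CC1SCCCS1
F2 | step 12 | tert-butyldimethylsilyl ether of F1 | ClCCC[C@](O[Si](C)(C)C(C)(C)C)(CC1(CCCCCCC/C=C\C/C=C\CCCCC)SCCCS1)CC1SCCCS1
F3 | step 14 | 7-[(tert-butyldimethylsilyl)oxy]-7-[(10Z,13Z)-2-oxononadeca-10,13-dien-1-yl]-1,4-dioxaspiro[4.5]decane, C7 configured as C3 of 25 | CCCCC/C=C\C/C=C\CCCCCCCC(=O)C[C@@]1(O[Si](C)(C)C(C)(C)C)CCCC2(OCCO2)C1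
F4 | step 14 | 7-[(tert-butyldimethylsilyl)oxy]-7-[(10Z,13Z)-2-hydroxynonadeca-10,13-dien-1-yl]-1,4-dioxaspiro[4.5]decane, both epimers at the new carbinol | CCCCC/C=C\C/C=C\CCCCCCCC(O)C[C@@]1(O[Si](C)(C)C(C)(C)C)CCCC2(OCCO2)C1
F5 | step 14 | 3-[(tert-butyldimethylsilyl)oxy]-3-[(10Z,13Z)-2-hydroxynonadeca-10,13-dien-1-yl]cyclohexan-1-one, both epimers at the side-chain carbinol | CCCCC/C=C\C/C=C\CCCCCCCC(O)C[C@@]1(O[Si](C)(C)C(C)(C)C)CCCC(=O)C1
F6 | step 16 | (5S)-5-hydroxy-5-[(10Z,13Z)-2-oxononadeca-10,13-dien-1-yl]-2-(phenylselanyl)cyclohexan-1-one, both C2 epimers | CCCCC/C=C\C/C=C\CCCCCCCC(=O)C[C@@]1(O)CCC([Se]c2ccccc2)C(=O)C1
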